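Assumption: the SMILES has no stereodescriptors and no stereocentres; the only stereoelement is the hindered 6,8'-biaryl axis, which is undefined, so the target is made as drawn (racemic axis, separable on a chiral column if one atropisomer is wanted).

## Retrosynthetic overview

- Quinone ring first: catechol (1) + bromoethane (2) → 2-ethoxyphenol (3) → 2-ethoxy-1,4-benzoquinone (4), which already carries the OEt of each half.
- Benzenoid ring second: methyl 3-methylbut-2-enoate (5) → vinylketene acetal (6); regioselective Diels–Alder/aromatisation of 4 + 6 → 3-ethoxy-7-methyljuglone (7).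
- Key disconnection, made last: the C6–C8' biaryl bond of the target (8) ⇒ two identical molecules of 7, joined by a phenoxyl-radical ortho–para dehydrodimerisation on the unprotected hydroxyquinone.

## Route

**Step 1**
Reactants: 1 catechol (benzene-1,2-diol); 2 bromoethane
Product: 3 2-ethoxyphenol
Conditions: EtBr (0.8 equiv), K2CO3, DMF, 60 °C, N2 (excess catechol, recovered)
Reagents that add atoms: bromoethane, CCBr (compound 2)
Why: Williamson ether synthesis; using catechol in excess keeps dialkylation low, and 3 is separated from catechol and 1,2-diethoxybenzene by extraction/distillation.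

**Step 2**
Reactants: 3 2-ethoxyphenol
Product: 4 2-ethoxy-1,4-benzoquinone
Conditions: (KSO3)2NO (2.5 equiv), KH2PO4 buffer, H2O/acetone, 0 °C → rt
Reagents that add atoms: Fremy's salt, [K+].[K+].[O]N(S(=O)(=O)[O-])S(=O)(=O)[O-] (supplies the new carbonyl O)
Why: Teuber oxidation; a phenol with a free para position goes to the p-quinone, as is well established for guaiacol.

**Step 3**
Reactants: 5 methyl 3-methylbut-2-enoate
Product: 6 1-methoxy-3-methyl-1-(trimethylsilyloxy)buta-1,3-diene (E/Z mixture at C1=C2, of no consequence)
Conditions: LDA, THF, −78 °C; TMSCl, −78 °C → rt; distil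
Reagents that add atoms: chlorotrimethylsilane, C[Si](C)(C)Cl
Why: γ-deprotonation of the enoate to the dienolate and O-silylation gives the vinylketene acetal (Brassard-type diene).

**Step 4**
Reactants: 4 2-ethoxy-1,4-benzoquinone; 6 vinylketene acetal (1.3 equiv)
Product: 7 3-ethoxy-5-hydroxy-7-methyl-1,4-naphthoquinone (3-ethoxy-7-methyljuglone)
Conditions: CH2Cl2, −40 °C → rt; SiO2 (aromatisation, loss of MeOH/TMS); then Ag2O, MgSO4, rt
Reagents that add atoms: none
Why: Diels–Alder at the unsubstituted C5=C6 bond of 4, where the OEt makes C4=O a vinylogous-ester carbonyl so that C1=O polarises the dienophile: the CH2 terminus of 6 bonds to C5 and the acetal carbon to C6, which after aromatisation to the 1,4,5-triol and Ag2O oxidation puts the new OH peri to the carbonyl flanked by OEt (3-ethoxy, not 2-ethoxy); no stereocentre survives.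

**Step 5**
Reactants: 7 3-ethoxy-7-methyljuglone (two molecules)
Product: 8 3,3'-diethoxyisodiospyrin (target)
Conditions: BDD anode/Pt cathode, divided cell, 7 (0.1 M) in HFIP, MeBu3N·O3SOMe (0.1 M), 2,6-lutidine (1 equiv), 5 mA cm⁻², ~1.0 F mol⁻¹, 40 °C; stop near 50% conversion, recycle 7
Reagents that add atoms: none
Why: Proposed new method: anodic proton-coupled oxidation of the 5-OH gives an HFIP-stabilised phenoxyl radical with spin at C6 (ortho) and C8 (para), which forms a C–C bond with a second molecule of 7 and re-aromatises by loss of e⁻/H⁺; 8,8'-coupling is sterically shut off (each C8 is flanked by 7-Me and the peri C1=O), so the para carbon of one unit should pair with the less hindered ortho C6 of the other (6,8'), with the symmetric 6,6'-dimer as the expected by-product and the 3-OEt vinylogous ester suppressing the usual Michael-type dimerisation through the quinone ring; the closest known reaction type is anodic dehydrogenative homocoupling of phenols bearing acyl/ester groups at BDD in HFIP (and the biogenetic phenol coupling of 7-methyljuglone to isodiospyrin); the axis forms racemic.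

## Compound list

1 | catechol | Oc1ccccc1O | starting material
2 | bromoethane | CCBr | starting material
3 | 2-ethoxyphenol | CCOc1ccccc1O | intermediate
4 | 2-ethoxy-1,4-benzoquinone | CCOC1=CC(=O)C=CC1=O | intermediate
5 | methyl 3-methylbut-2-enoate | COC(=O)C=C(C)C | starting material
6 | 1-methoxy-3-methyl-1-(trimethylsilyloxy)buta-1,3-diene (E/Z mixture) | COC(=CC(C)=C)O[Si](C)(C)C | intermediate
7 | 3-ethoxy-5-hydroxy-7-methyl-1,4-naphthoquinone | CCOC1=CC(=O)c2cc(C)cc(O)c2C1=O | intermediate
8 | 3,3'-diethoxyisodiospyrin (3,3'-diethoxy-5,5'-dihydroxy-7,7'-dimethyl-6,8'-binaphthalene-1,4:1',4'-diquinone; axis not specified) | CCOC1=CC(=O)c2cc(C)c(-c3c(C)cc(O)c4c3C(=O)C=C(OCC)C4=O)c(O)c2C1=O | target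

## Summary

Total steps: 5. Longest linear sequence: 4 (steps 1, 2, 4, 5; step 3 is a one-step side branch).

Steps most likely to fail, with fallbacks:

1. **Step 5 (dimerisation).** The hydroxyquinone may be too electron-poor to couple, or the 6,6'- or quinone-ring-linked isomers may dominate. Fallback: abandon the homodimerisation for a regiodefined cross-coupling of reduced, O-methylated halves. One half is 7 converted to its 1,4-dimethoxy-5-naphthol (reacting at C6); the other carries a halogen at C8 from the outset (8-chloro-7-methyljuglone series from 4-chloro-3-methylphenol + maleic anhydride, AlCl3/NaCl). Join them by photostimulated SRN1 arylation of the naphthoxide (or Suzuki coupling), then oxidise both rings back to quinones with CAN.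

2. **Step 4 (Diels–Alder/aromatisation).** Michael-type addition of the ketene acetal, incomplete aromatisation/oxidation, or erosion of regiochemistry. Fallback: use a halogen-directed, self-aromatising cycloaddition of 6 with 2,6-dibromo-1,4-benzoquinone (phenol → 2,4,6-tribromophenol → HNO3) to give 3-bromo-7-methyljuglone, then replace Br by OEt through addition–elimination (EtOH, NaOEt or Et3N).

3. **Step 2 (Fremy oxidation).** Over-oxidation or coupling of the electron-rich phenol. Fallback: a two-electron route through the quinone monoketal: PhI(OAc)2 in MeOH to 2-ethoxy-4,4-dimethoxycyclohexa-2,5-dienone, then mild aqueous acid to 4.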